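The six-membered carbocycle is numbered C1 (quaternary epoxide carbon), C2 (carbinol carbon), C3 (benzoyloxy carbon), C4=C5 (alkene) and C6 (epoxide CH). It is a cyclohex-4-ene with oxygen on both allylic carbons C3 and C6, which is the retron of a Diels–Alder reaction. Disconnecting C1–C6 and C2–C3 leads to an (E,E)-1-benzoyloxy-4-silyloxybutadiene (C3–C6) and a (Z)-2-bromo-3-silyloxyacrolein (C1–C2 plus the formyl carbon). One catalytic asymmetric [4+2] cycloaddition closes the ring and sets C1, C2, C3 and C6. The epoxide is closed afterwards by the C6 oxygen displacing the C1 bromide trans to it.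

Key step: step 3

Remark: (1E,3E)-buta-1,3-diene-1,4-diyl diacetate and bromomalonaldehyde are taken as purchasable; the ring numbering above is used in all names of the cyclohexene compounds.

Step 1
Reactants: 1 (1E,3E)-buta-1,3-diene-1,4-diyl diacetate
Product: 4 (1E,3E)-4-[(tert-butyldimethylsilyl)oxy]buta-1,3-dien-1-yl benzoate, via dipotassium dienediolate 2 (not isolated), via potassium benzoyloxydienolate 3 (not isolated)
Conditions: KOtBu (2.0 equiv), THF, −78 °C; BzCl (1.0 equiv), −78 °C; TBSCl (1.2 equiv), −78 → 0 °C
Reagents that add atoms: benzoyl chloride O=C(Cl)c1ccccc1; tert-butyldimethylsilyl chloride CC(C)(C)[Si](C)(C)Cl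
Why: tert-butoxide cleaves both enol acetates to the dienediolate with retention of the E,E geometry (enolate generation from enol esters), the dianion is far more nucleophilic than the monoanion so one equivalent of benzoyl chloride should O-acylate once, and the silyl chloride then caps the remaining enolate oxygen (enolate O-acylation and O-silylation).

Step 2
Reactants: 5 bromomalonaldehyde (2-bromopropanedial)
Product: 6 (Z)-2-bromo-3-[(tert-butyldimethylsilyl)oxy]prop-2-enal
Conditions: TBSCl, Et3N, CH2Cl2, 0 °C
Reagents that add atoms: tert-butyldimethylsilyl chloride CC(C)(C)[Si](C)(C)Cl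
Why: O-silylation of the acidic enol of the 1,3-dialdehyde should give the extended vinylogous silyl ester with the silyloxy group trans to the formyl group and cis to bromine, which is the geometry that later places the C2 oxygen trans to the C1 carbon substituent (silyl enol ether formation).

Step 3
Reactants: 4 (1E,3E)-4-[(tert-butyldimethylsilyl)oxy]buta-1,3-dien-1-yl benzoate; 6 (Z)-2-bromo-3-[(tert-butyldimethylsilyl)oxy]prop-2-enal
Product: 7 (1R,2S,3R,6S)-1-bromo-2,6-bis[(tert-butyldimethylsilyl)oxy]-1-formylcyclohex-4-en-3-yl benzoate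
Conditions: (R)-diphenylprolinol-derived B-(o-tolyl)oxazaborolidine C24H24BNO (20 mol %) protonated by (CF3SO2)2NH (18 mol %), CH2Cl2, −78 → −20 °C
Reagents that add atoms: none
Why: The oxazaborolidinium ion binds the formyl oxygen of 6 (boron syn to the formyl hydrogen, which contacts the ring oxygen), and the s-trans enal then undergoes a concerted, asynchronous [4+2] cycloaddition with s-cis 4 in which the benzoyloxy-bearing diene terminus bonds first to the silyloxy-bearing β-carbon. The closest known reaction type is the chiral oxazaborolidinium-catalysed Diels–Alder reaction of 2-bromoacrolein and β-substituted 2-bromo enals with acyclic oxygenated dienes. The six-membered ring closes by suprafacial [π4s+π2s] union that forms C1–C6 and C2–C3 and leaves the C4=C5 double bond. The cis relationship of the C3 and C6 oxygens comes from the E,E diene geometry, the cis relationship of bromine and the C2 oxygen from the Z dienophile geometry, and the formyl group ends up cis to both diene oxygens through endo orientation of the complexed formyl group. The absolute configuration comes from the catalyst, whose carbinol aryl group shields one enal face so that the diene should add to the Si face of the α-carbon; the (R)-catalyst is the enantiomer that the formyl C–H···O binding model predicts for this. The step needs ortho regiochemistry and C=C over C=O periselectivity: the silyloxy group is a stronger donor than benzoyloxy, so the benzoyloxy terminus is the nucleophilic end and matches the electrophilic β-carbon of 6, and the low nucleophilicity of that acyloxy-substituted terminus together with the low temperature disfavours attack at the formyl carbon.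

Step 4
Reactants: 7 (1R,2S,3R,6S)-1-bromo-2,6-bis[(tert-butyldimethylsilyl)oxy]-1-formylcyclohex-4-en-3-yl benzoate
Product: 8 (1R,2S,3R,6S)-1-bromo-2,6-bis[(tert-butyldimethylsilyl)oxy]-1-(hydroxymethyl)cyclohex-4-en-3-yl benzoate
Conditions: NaBH4, THF/MeOH, −40 °C; AcOH quench
Reagents that add atoms: none
Why: borohydride should reduce the aldehyde chemoselectively beside the benzoate, the silyl ethers and the tertiary bromide, and the cold protic medium with an acidic quench keeps the bromohydrin alkoxide from closing to a spiro-epoxide; no stereocenter is created (NaBH4 carbonyl reduction).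

Step 5
Reactants: 8 (1R,2S,3R,6S)-1-bromo-2,6-bis[(tert-butyldimethylsilyl)oxy]-1-(hydroxymethyl)cyclohex-4-en-3-yl benzoate
Product: 9 (1R,2S,3R,6S)-1-[(benzoyloxy)methyl]-1-bromo-2,6-bis[(tert-butyldimethylsilyl)oxy]cyclohex-4-en-3-yl benzoate
Conditions: BzCl, pyridine, DMAP (cat.), CH2Cl2, 0 °C → rt
Reagents that add atoms: benzoyl chloride O=C(Cl)c1ccccc1
Why: acylation of the primary alcohol installs the second benzoate of the target under conditions too weakly basic to trigger bromohydrin closure, and it removes the exocyclic oxygen as a competitor for the bromide in the next step (nucleophile-catalysed esterification).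

Step 6
Reactants: 9 (1R,2S,3R,6S)-1-[(benzoyloxy)methyl]-1-bromo-2,6-bis[(tert-butyldimethylsilyl)oxy]cyclohex-4-en-3-yl benzoate
Product: 12 (1R,2S,3R,6S)-1-[(benzoyloxy)methyl]-2-hydroxy-7-oxabicyclo[4.1.0]hept-4-en-3-yl benzoate (target), via C6 bromohydrin 10 (not isolated), via epoxy silyl ether 11 (not isolated)
Conditions: Bu4NF (2.5 equiv), AcOH (1.2 equiv), THF, 0 °C → rt
Reagents that add atoms: none
Why: fluoride should cleave the less hindered allylic C6 silyl ether first, the C6 oxygen lies trans-diaxial to the tertiary C1 bromide and closes the epoxide by intramolecular SN2 with inversion at C1 (halohydrin cyclisation), so the epoxide oxygen stays cis to the C3 benzoate and trans to the C2 oxygen, while the acetic acid buffer protonates the C2 alkoxide set free from the second silyl ether and so suppresses benzoyl migration and Payne rearrangement.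

Compound list
1 | (1E,3E)-buta-1,3-diene-1,4-diyl diacetate | CC(=O)O/C=C/C=C/OC(C)=O | starting material
2 | dipotassium (1E,3E)-buta-1,3-diene-1,4-bis(olate) | [K+].[K+].[O-]/C=C/C=C/[O-] | intermediate
3 | potassium (1E,3E)-4-(benzoyloxy)buta-1,3-dien-1-olate | [K+].[O-]/C=C/C=C/OC(=O)c1ccccc1 | intermediate
4 | (1E,3E)-4-[(tert-butyldimethylsilyl)oxy]buta-1,3-dien-1-yl benzoate | O=C(O/C=C/C=C/O[Si](C)(C)C(C)(C)C)c1ccccc1 | intermediate
5 | bromomalonaldehyde (2-bromopropanedial) | O=CC(Br)C=O | starting material
6 | (Z)-2-bromo-3-[(tert-butyldimethylsilyl)oxy]prop-2-enal | O=C/C(Br)=C/O[Si](C)(C)C(C)(C)C | intermediate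
7 | (1R,2S,3R,6S)-1-bromo-2,6-bis[(tert-butyldimethylsilyl)oxy]-1-formylcyclohex-4-en-3-yl benzoate | O=C[C@]1(Br)[C@@H](O[Si](C)(C)C(C)(C)C)[C@H](OC(=O)c2ccccc2)C=C[C@@H]1O[Si](C)(C)C(C)(C)C | intermediate
8 | (1R,2S,3R,6S)-1-bromo-2,6-bis[(tert-butyldimethylsilyl)oxy]-1-(hydroxymethyl)cyclohex-4-en-3-yl benzoate | OC[C@]1(Br)[C@@H](O[Si](C)(C)C(C)(C)C)[C@H](OC(=O)c2ccccc2)C=C[C@@H]1O[Si](C)(C)C(C)(C)C | intermediate
9 | (1R,2S,3R,6S)-1-[(benzoyloxy)methyl]-1-bromo-2,6-bis[(tert-butyldimethylsilyl)oxy]cyclohex-4-en-3-yl benzoate | O=C(OC[C@]1(Br)[C@@H](O[Si](C)(C)C(C)(C)C)[C@H](OC(=O)c2ccccc2)C=C[C@@H]1O[Si](C)(C)C(C)(C)C)c1ccccc1 | intermediate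
10 | (1R,2S,3R,6S)-1-[(benzoyloxy)methyl]-1-bromo-2-[(tert-butyldimethylsilyl)oxy]-6-hydroxycyclohex-4-en-3-yl benzoate | O=C(OC[C@]1(Br)[C@@H](O[Si](C)(C)C(C)(C)C)[C@H](OC(=O)c2ccccc2)C=C[C@@H]1O)c1ccccc1 | intermediate
11 | (1S,2S,3R,6S)-1-[(benzoyloxy)methyl]-2-[(tert-butyldimethylsilyl)oxy]-7-oxabicyclo[4.1.0]hept-4-en-3-yl benzoate | O=C(OC[C@]12O[C@H]1C=C[C@@H](OC(=O)c1ccccc1)[C@@H]2O[Si](C)(C)C(C)(C)C)c1ccccc1 | intermediate
12 | (1R,2S,3R,6S)-1-[(benzoyloxy)methyl]-2-hydroxy-7-oxabicyclo[4.1.0]hept-4-en-3-yl benzoate | O=C(OC[C@]12O[C@H]1C=C[C@@H](OC(=O)c1ccccc1)[C@@H]2O)c1ccccc1 | target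

Total step count: 6. Longest linear sequence: 5 (steps 1, 3, 4, 5, 6); step 2 is a one-step branch.

Steps most likely to fail

Step 3. The cycloaddition may be too slow because the β-silyloxy group makes the dienophile a push–pull alkene, the diene may attack the formyl carbon instead of the C=C bond, and endo or facial selectivity may erode; should only the sense of induction be opposite to the model, the enantiomeric catalyst serves. The fallback gives up catalytic enantiocontrol for a kinetic resolution. It sets out from 4 and 6, which are heated without catalyst (toluene, BHT, 110 °C, sealed vessel) to give racemic adduct, that is 7 together with the mirror-image adduct ent-7 F1. Reduction with NaBH4 as in step 4 gives 8 together with the mirror-image alcohol ent-8 F2. A screened immobilised lipase with vinyl benzoate then benzoylates one enantiomer of the primary alcohol, the aim being to convert 8 and leave ent-8 F2 behind; the fallback comes back to the route at 9.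

Step 1. Mono-selectivity in the acylation of the dianion may be lost (double benzoylation or double silylation), or C-acylation may intervene. The fallback replaces the dianion by two charge-controlled mono-cleavages. It sets out from 1: one equivalent of KOtBu (THF, −78 °C) cleaves a single acetate, because the remaining ester of the resulting potassium (1E,3E)-4-acetoxybuta-1,3-dien-1-olate F3 is deactivated by the negative charge, and BzCl gives the isolable mixed diester (1E,3E)-4-acetoxybuta-1,3-dien-1-yl benzoate F4. A second equivalent of KOtBu removes the acetyl group in preference to the less electrophilic benzoyl group, which comes back to the route at 3, and TBSCl gives 4.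

Step 6. Once the C2 hydroxyl is free under basic fluoride, the benzoyl group may migrate from O3 to O2, the epoxy alcohol may undergo Payne rearrangement, or HBr may be lost by E2 before ring closure. The fallback separates deprotection from ring closure. It sets out from 9: HF·pyridine in THF/pyridine (0 °C → rt) removes both silyl groups under acidic conditions to give the bromo diol (1R,2S,3R,6S)-1-[(benzoyloxy)methyl]-1-bromo-2,6-dihydroxycyclohex-4-en-3-yl benzoate F5. One equivalent of DBU (CH2Cl2, 0 °C) then closes the epoxide from the only hydroxyl that is trans to bromine and is consumed as its hydrobromide, so no free base remains; this comes back to the route at 12.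

Further compounds
F1 | step 3 | (1S,2R,3S,6R)-1-bromo-2,6-bis[(tert-butyldimethylsilyl)oxy]-1-formylcyclohex-4-en-3-yl benzoate (ent-7) | O=C[C@@]1(Br)[C@H](O[Si](C)(C)C(C)(C)C)[C@@H](OC(=O)c2ccccc2)C=C[C@H]1O[Si](C)(C)C(C)(C)C
F2 | step 3 | (1S,2R,3S,6R)-1-bromo-2,6-bis[(tert-butyldimethylsilyl)oxy]-1-(hydroxymethyl)cyclohex-4-en-3-yl benzoate (ent-8) | OC[C@@]1(Br)[C@H](O[Si](C)(C)C(C)(C)C)[C@@H](OC(=O)c2ccccc2)C=C[C@H]1O[Si](C)(C)C(C)(C)C
F3 | step 1 | potassium (1E,3E)-4-acetoxybuta-1,3-dien-1-olate | [K+].[O-]/C=C/C=C/OC(C)=O
F4 | step 1 | (1E,3E)-4-acetoxybuta-1,3-dien-1-yl benzoate | CC(=O)O/C=C/C=C/OC(=O)c1ccccc1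
F5 | step 6 | (1R,2S,3R,6S)-1-[(benzoyloxy)methyl]-1-bromo-2,6-dihydroxycyclohex-4-en-3-yl benzoate | O=C(OC[C@]1(Br)[C@@H](O)[C@H](OC(=O)c2ccccc2)C=C[C@@H]1O)c1ccccc1
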